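Everything rests on the C12–C13 bond. Ring D is carried as a spiro cyclopent-3-ene whose arms C14/C15 and carbons C13/C16 are equivalent, so C8 is not yet a stereocentre. After rings A and B are built (Rh-carbenoid C–H insertion for B, a 19,20-lactone-tethered Michael/aldol annulation for A), the alkene becomes a symmetric enediol bis(silyl) ether. Fluoride then releases an α-silyloxy enolate that C-alkylates the C12 tosylate of the 9α side chain. This closes ring C (C8, C9, C11, C12, C13, C14) last, creates the C13 carbinol and C16 ketone, and fixes C8 and C13 in one operation by exploiting the local mirror symmetry of ring D about C8.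

Key step: step 21

Remark 1: gibberellane numbering (C1–C20) is used for all intermediates; α is the face of C20 and β the face of H-5 and H-9 of the target.
Remark 2 (assumptions): enolisable or converging centres are left unspecified in the SMILES (C6 and C10 in 8–12, the tether CH in 18 and 19, ring D of 29); the (R)-catalyst of step 3 is chosen from the usual shielding model of the iminium ion; the 20-oxo 19-acid of 36 and 37 is drawn in its open form, which can close reversibly to a lactol.

Step 1
Reactants: 1 methyl cyclopent-3-ene-1-carboxylate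
Product: 2 cyclopent-3-ene-1-carbaldehyde
Conditions: DIBAL-H (1.05 equiv), CH2Cl2, −78 °C; Rochelle salt work-up
Reagents that add atoms: none
Why: At −78 °C DIBAL-H should stop at the aluminium hemiacetal, which gives the aldehyde on work-up (partial ester reduction), and no stereocentre is formed.

Step 2
Reactants: 2 cyclopent-3-ene-1-carbaldehyde; 3 (triphenylphosphoranylidene)acetaldehyde
Product: 4 (2E)-3-(cyclopent-3-en-1-yl)prop-2-enal
Conditions: toluene, 80 °C
Reagents that add atoms: (triphenylphosphoranylidene)acetaldehyde (3), O=CC=P(c1ccccc1)(c1ccccc1)c1ccccc1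
Why: Wittig olefination with the stabilised formylmethylene ylide should give the E-enal, and no stereocentre is formed.

Step 3
Reactants: 4 (2E)-3-(cyclopent-3-en-1-yl)prop-2-enal; 5 dimethyl 3-oxopentanedioate
Product: 8 keto lactone, via Michael aldehyde 6 (not isolated), via hydroxy keto diester 7 (not isolated)
Conditions: (R)-α,α-diphenylprolinol trimethylsilyl ether (10 mol%), PhCO2H (10 mol%), 5 (2 equiv), CH2Cl2, 0 °C; then NaBH(OAc)3, AcOH, 0 → 23 °C; then DBU (0.2 equiv), toluene, 50 °C
Reagents that add atoms: dimethyl 3-oxopentanedioate (5), COC(=O)CC(=O)CC(=O)OC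
Why: Iminium-catalysed Michael addition (Jørgensen–Hayashi catalyst) of the dicarbonyl CH2 to the E-enal creates C9, the silyloxydiphenylmethyl group of the (R)-catalyst shielding one face of the iminium ion so that the (R)-centre should form, after which NaBH(OAc)3 reduces only the aldehyde and base-mediated transesterification closes the six-membered lactone onto the adjacent ester carbon C20.

Step 4
Reactants: 8 keto lactone
Product: 9 diazo keto lactone
Conditions: 4-acetamidobenzenesulfonyl azide, Et3N, MeCN, 0 → 23 °C
Reagents that add atoms: 4-acetamidobenzenesulfonyl azide, CC(=O)Nc1ccc(cc1)S(=O)(=O)N=[N+]=[N-]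
Why: Regitz diazo transfer should take place at C6, the only CH2 flanked by two carbonyl groups, because the C10 methine cannot give a diazo compound without C–C cleavage.

Step 5
Reactants: 9 diazo keto lactone
Product: 10 spiro keto ester
Conditions: Rh2(OAc)4 (1 mol%), CH2Cl2, 40 °C, slow addition
Reagents that add atoms: none
Why: The Rh(II) carbenoid of the α-diazo β-keto ester inserts into a C–H bond five atoms away (carbenoid 1,5 C–H insertion to a cyclopentanone) and should prefer the tertiary C8–H of the cyclopentenyl group over the CH2 next to oxygen, which closes ring B and makes C8 a spiro carbon with two identical arms, so no fixed stereocentre is added.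

Step 6
Reactants: 10 spiro keto ester
Product: 11 enol triflate
Conditions: Tf2O, iPr2NEt, CH2Cl2, −78 °C
Reagents that add atoms: trifluoromethanesulfonic anhydride, O=S(=O)(OS(=O)(=O)C(F)(F)F)C(F)(F)F
Why: The doubly activated C5 ketone is enolised and should be O-sulfonylated (enol triflate formation), and either enol regioisomer is usable because both lead to the same dienolate in step 8.

Step 7
Reactants: 11 enol triflate
Product: 12 enoate lactone
Conditions: Pd(OAc)2 (5 mol%), PPh3, HCO2H, Et3N, DMF, 60 °C
Reagents that add atoms: none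
Why: Pd(0) inserts into the vinyl C–OTf bond and formate delivers hydride (palladium-catalysed reduction of an enol triflate), which removes the C5 oxygen and should leave the 5,6-enoate.

Step 8
Reactants: 12 enoate lactone
Product: 14 acetal lactone, via lithium dienolate 13 (not isolated)
Conditions: LDA (1.1 equiv), THF, −78 °C; then (MeO)2CH+ BF4− [from HC(OMe)3 and BF3·OEt2, CH2Cl2, −30 °C], −78 → −40 °C
Reagents that add atoms: dimethoxycarbenium tetrafluoroborate (made in the flask from trimethyl orthoformate), CO[CH+]OC.F[B-](F)(F)F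
Why: The cross-conjugated dienolate should be alkylated by the dialkoxycarbenium ion at C10, the terminus not flanked by the quaternary C8 (enolate formylation at the acetal level), and the new carbon must enter trans to C11 because the lactone stays cis-fused, which sets C10 with C20 cis to the C9 chain.

Step 9
Reactants: 14 acetal lactone
Product: 15 acetal diol
Conditions: LiBH4, THF, 0 → 23 °C
Reagents that add atoms: none
Why: LiBH4 should reduce the δ-lactone to the diol faster than the hindered conjugated methyl ester and does not touch the acetal (chemoselective lactone reduction), and no stereocentre changes.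

Step 10
Reactants: 15 acetal diol
Product: 16 acetal monoacetate
Conditions: Ac2O (1.05 equiv), 2,4,6-collidine, CH2Cl2, −20 °C
Reagents that add atoms: acetic anhydride, CC(=O)OC(C)=O
Why: Acylation at low temperature should discriminate the unhindered primary C12–OH from the neopentyl C20–OH (selective acetylation).

Step 11
Reactants: 16 acetal monoacetate; 17 ethyl 2-methyl-3-oxobutanoate
Product: 18 tether acetal
Conditions: 17 (3 equiv), DMAP (0.2 equiv), toluene, 110 °C, ethanol distilled off
Reagents that add atoms: ethyl 2-methyl-3-oxobutanoate (17), CCOC(=O)C(C)C(C)=O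
Why: DMAP-catalysed transesterification of the β-keto ester proceeds through the acylketene, which should be trapped by the free C20–OH, and the tether CH remains an enolisable epimeric centre.

Step 12
Reactants: 18 tether acetal
Product: 19 tether aldehyde
Conditions: PPTS, acetone/H2O, 55 °C
Reagents that add atoms: water, O
Why: Mild acid hydrolysis of the dimethyl acetal should free the non-enolisable C1 aldehyde without touching the esters.

Step 13
Reactants: 19 tether aldehyde
Product: 22 enone lactone, via Michael adduct 20 (not isolated), via ketol 21 (not isolated)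
Conditions: Cs2CO3 (1.5 equiv), MeCN, 23 → 60 °C
Reagents that add atoms: none
Why: The β-keto ester should add to C5 of the enoate in a 6-exo-trig Michael addition delivered by the C20 tether to the α-face (this sets C5 with 5β-H and the trans A/B fusion), the reversible addition funnels through the C4 epimer whose acetyl group reaches the C1 aldehyde, and aldol condensation then closes ring A and locks C4 as a bridgehead of the 19,20-lactone, while C6 is protonated on the open β-face to the 6α ester that step 17 corrects.

Step 14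
Reactants: 22 enone lactone
Product: 24 3-ketone, via silyl enol ether 23 (not isolated)
Conditions: [(Ph3P)CuH]6 (5 mol%), PhMe2SiH (1.5 equiv), toluene, 23 °C; then 1 M HCl, THF
Reagents that add atoms: none
Why: Copper hydride should add to C1 of the enone (1,4-hydrosilylation with Stryker's reagent), leaves the isolated alkene, esters and lactone untouched, and the silyl enol ether gives the ketone on acidic work-up.

Step 15
Reactants: 24 3-ketone
Product: 25 3β-alcohol
Conditions: K-Selectride (1.2 equiv), THF, −78 °C; AcOH quench at −78 °C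
Reagents that add atoms: none
Why: The bulky hydride should attack the C3 ketone along the equatorial trajectory and give the axial 3β-alcohol (Selectride reduction), the esters and the lactone being slower at −78 °C.

Step 16
Reactants: 25 3β-alcohol
Product: 26 3-O-TBS ether
Conditions: TBSOTf, 2,6-lutidine, CH2Cl2, 0 °C
Reagents that add atoms: tert-butyldimethylsilyl trifluoromethanesulfonate, CC(C)(C)[Si](C)(C)OS(=O)(=O)C(F)(F)F
Why: The silyl triflate should silylate the hindered axial alcohol (silyl ether formation), which blocks retro-aldol cleavage of C3–C4 and later oxidation at C3.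

Step 17
Reactants: 26 3-O-TBS ether
Product: 27 12-alcohol
Conditions: NaOMe (2 equiv), MeOH, 60 °C; then AcOH
Reagents that add atoms: none
Why: Methoxide should remove the acetate by transesterification and equilibrate C6 through the ester enolate to the more stable 6β ester, trans to the C4 substituent on C5 (thermodynamic epimerisation), while the lactone closes again on acidification.

Step 18
Reactants: 27 12-alcohol
Product: 28 12-tosylate
Conditions: TsCl, pyridine, DMAP (cat.), CH2Cl2, 0 → 23 °C
Reagents that add atoms: 4-toluenesulfonyl chloride, Cc1ccc(cc1)S(Cl)(=O)=O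
Why: Sulfonylation of the only free alcohol should give the primary tosylate (leaving-group installation).

Step 19
Reactants: 28 12-tosylate
Product: 29 acyloin
Conditions: RuCl3·xH2O (1 mol%), Oxone, NaHCO3, EtOAc/MeCN/H2O, 23 °C
Reagents that add atoms: potassium peroxymonosulfate (Oxone), OOS(=O)(=O)[O-].[K+]
Why: Catalytically generated RuO4 should oxidise the only alkene to the α-hydroxy ketone (ketohydroxylation), and the isomers differ only in how the acyloin sits on the two equivalent arms, so all give the same enediol ether in step 20.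

Step 20
Reactants: 29 acyloin
Product: 30 enediol bis(TMS) ether
Conditions: TMSOTf (2.5 equiv), Et3N (4 equiv), CH2Cl2, 0 → 23 °C
Reagents that add atoms: trimethylsilyl trifluoromethanesulfonate, C[Si](C)(C)OS(=O)(=O)C(F)(F)F
Why: O-silylation and reversible enolisation toward the oxygen-bearing carbon (thermodynamic silyl enol ether formation) should give the tetrasubstituted 1,2-bis(silyloxy)alkene, in which the two arms of ring D are equivalent again so that C8 is not a stereocentre.

Step 21
Reactants: 30 enediol bis(TMS) ether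
Product: 33 hydroxy ketone, via ammonium enolate 31 (not isolated), via 13-O-TMS ketone 32 (not isolated)
Conditions: TBAT (1.1 equiv), THF (0.005 M), −78 → 0 °C; then 0.5 M citric acid, THF, 0 °C
Reagents that add atoms: none
Why: Fluoride from TBAT cleaves one O–Si bond of the symmetric enediol bis(silyl) ether, the two α-silyloxy enolates that can result interconvert by 1,4 O-to-O silyl shift, and the one whose nucleophilic carbon lies on the α-arm displaces the C12 tosylate by SN2. The closest known reactions are the C-alkylation of acyloin enediolates released from 1,2-bis(trimethylsilyloxy)alkenes and the fluoride-mediated alkylation of silyl enol ethers. Ring C (C8, C9, C11, C12, C13, C14) closes in a 6-(enolexo)-exo-tet mode and completes the bicyclo[3.2.1]octane with the C16 ketone in the two-carbon bridge. C8 and C13 become stereocentres only now and both are controlled by C9: the 9α chain can reach only the sp2 carbon on the α-side of ring B, so this carbon becomes C13 and its CH2 becomes C14 (cis B/C fusion), and the bridged ring leaves one configuration for C13. The step needs C- instead of O-alkylation and attack by the oxygen-bearing carbon instead of a CH2 carbon; the first is secured by the six- against seven-membered ring, the second by the regiodefined enediol ether, which cannot give the C14 or C15 enolate without proton transfer. Acylation of the enolate by the ester or lactone would give a non-enolisable β-dicarbonyl and is reversible, whereas the alkylation is not.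

Step 22
Reactants: 33 hydroxy ketone
Product: 34 methylene lactone
Conditions: Zn, CH2Br2, TiCl4 (pre-formed reagent), THF/CH2Cl2, 0 → 23 °C
Reagents that add atoms: dibromomethane, BrCBr
Why: The Zn/CH2Br2/TiCl4 reagent (Lombardo methylenation) should convert the hindered C16 ketone into the exocyclic alkene under non-basic conditions, which avoids base-induced α-ketol rearrangement of the 13-hydroxy-16-ketone.

Step 23
Reactants: 34 methylene lactone
Product: 36 3-O-TBS aldehyde diacid, via hydroxy dicarboxylate salt 35 (not isolated)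
Conditions: Bu4NOH (40% aq.), THF/MeOH, 60 °C; evaporate, dry (toluene azeotrope); then TPAP (5 mol%), NMO, 4 Å MS, MeCN/CH2Cl2, 23 °C; 1 M HCl to pH 3, 0 °C
Reagents that add atoms: tetrabutylammonium hydroxide, [OH-].CCCC[N+](CCCC)(CCCC)CCCC
Why: Hydroxide should hydrolyse the methyl ester and open the lactone to the hydroxy dicarboxylate, which cannot relactonise as its salt, and TPAP/NMO then oxidises the C20 alcohol, the only free primary or secondary one, to the aldehyde (Ley–Griffith oxidation), the 3-O-silyl ether preventing oxidation and retro-aldol at C3.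

Step 24
Reactants: 36 3-O-TBS aldehyde diacid
Product: 37 target CNP0236431.1
Conditions: HF·pyridine, pyridine, THF, 0 → 23 °C
Reagents that add atoms: none
Why: Buffered HF should cleave the Si–O bond of the TBS ether without acid-induced rearrangement of the 13-hydroxy-16-ene unit (fluoride desilylation), and no stereocentre is touched.

Compound list

1 | methyl cyclopent-3-ene-1-carboxylate | COC(=O)C1CC=CC1 | starting material
2 | cyclopent-3-ene-1-carbaldehyde | O=CC1CC=CC1 | intermediate
3 | (triphenylphosphoranylidene)acetaldehyde | O=CC=P(c1ccccc1)(c1ccccc1)c1ccccc1 | starting material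
4 | (2E)-3-(cyclopent-3-en-1-yl)prop-2-enal | O=C/C=C/C1CC=CC1 | intermediate
5 | dimethyl 3-oxopentanedioate | COC(=O)CC(=O)CC(=O)OC | starting material
6 | Michael aldehyde: dimethyl 2-[(1R)-1-(cyclopent-3-en-1-yl)-3-oxopropyl]-3-oxopentanedioate (C10 epimers, ring–chain tautomers) | COC(=O)CC(=O)C(C(=O)OC)[C@H](CC=O)C1CC=CC1 | intermediate (not isolated)
7 | hydroxy keto diester: dimethyl 2-[(1R)-1-(cyclopent-3-en-1-yl)-3-hydroxypropyl]-3-oxopentanedioate | COC(=O)CC(=O)C(C(=O)OC)[C@H](CCO)C1CC=CC1 | intermediate (not isolated)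
8 | keto lactone: methyl 3-[(4R)-4-(cyclopent-3-en-1-yl)-2-oxooxan-3-yl]-3-oxopropanoate | COC(=O)CC(=O)C1C(=O)OCC[C@@H]1C1CC=CC1 | intermediate
9 | diazo keto lactone: methyl 2-diazo-3-[(4R)-4-(cyclopent-3-en-1-yl)-2-oxooxan-3-yl]-3-oxopropanoate | COC(=O)C(=[N+]=[N-])C(=O)C1C(=O)OCC[C@@H]1C1CC=CC1 | intermediate
10 | spiro keto ester: ring B cyclopentanone (C5 ketone, CO2Me on C6) spiro-linked at C8 to cyclopent-3-ene (ring D) and fused at C9–C10 to the δ-lactone C10–C20(=O)–O–C12H2–C11H2–C9; C9 as in 8 | COC(=O)C1C(=O)C2C(=O)OCC[C@@H]2C13CC=CC3 | intermediate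
11 | enol triflate: 10 as its C5 enol triflate, C5(OTf)=C6(CO2Me) | COC(=O)C1=C(OS(=O)(=O)C(F)(F)F)C2C(=O)OCC[C@@H]2C13CC=CC3 | intermediate
12 | enoate lactone: 10 without the C5 oxygen, C5=C6 conjugated with the ester (its C5=C10 isomer may accompany it) | COC(=O)C1=CC2C(=O)OCC[C@@H]2C13CC=CC3 | intermediate
13 | lithium dienolate: O-lithio ketene acetal of 12, C20(OLi)=C10–C5=C6–CO2Me | COC(=O)C1=CC2=C(O[Li])OCC[C@@H]2C13CC=CC3 | intermediate (not isolated)
14 | acetal lactone: 12 with a dimethoxymethyl group (future C1, β) on C10, lactone cis-fused (C20 and C11 both α) | COC(=O)C1=C[C@]2(C(OC)OC)C(=O)OCC[C@@H]2C13CC=CC3 | intermediate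
15 | acetal diol: ring B cyclopentene (C5=C6–CO2Me), spiro ring D on C8, 9α-CH2CH2OH, C10 with CH2OH (C20, α) and CH(OMe)2 (C1, β) | COC(=O)C1=C[C@@](CO)(C(OC)OC)[C@H](CCO)C12CC=CC2 | intermediate
16 | acetal monoacetate: 15 with the C12 hydroxyl acetylated | COC(=O)C1=C[C@@](CO)(C(OC)OC)[C@H](CCOC(C)=O)C12CC=CC2 | intermediate
17 | ethyl 2-methyl-3-oxobutanoate | CCOC(=O)C(C)C(C)=O | starting material
18 | tether acetal: 16 with the C20 hydroxyl esterified by 2-methyl-3-oxobutanoic acid (future C19, C4, C18, C3, C2) | COC(=O)C1=C[C@@](COC(=O)C(C)C(C)=O)(C(OC)OC)[C@H](CCOC(C)=O)C12CC=CC2 | intermediate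
19 | tether aldehyde: 18 with the acetal replaced by the C1 aldehyde | COC(=O)C1=C[C@@](COC(=O)C(C)C(C)=O)(C=O)[C@H](CCOC(C)=O)C12CC=CC2 | intermediate
20 | Michael adduct: C4–C5 bond formed, δ-lactone C10–C20H2–O–C19(=O)–C4 cis-fused to ring B on the α-face, C4 with CH3 and acetyl, C10 with CHO, 5β-H, 6α-CO2Me | COC(=O)[C@H]1C2(CC=CC2)[C@@H](CCOC(C)=O)[C@@]3(C=O)COC(=O)[C@](C)(C(C)=O)[C@@H]13 | intermediate (not isolated)
21 | ketol: ring A closed by the C1–C2 bond, 1-hydroxy-3-oxo | COC(=O)[C@H]1C2(CC=CC2)[C@@H](CCOC(C)=O)[C@]3(COC4=O)C(O)CC(=O)[C@]4(C)[C@@H]13 | intermediate (not isolated)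
22 | enone lactone: rings A, B, D; ring A 1-en-3-one; 19,20-lactone (C19 and C20 both α); 4β-CH3; 5β-H; 6α-CO2Me; 9β-H with 9α-CH2CH2OAc; spiro cyclopent-3-ene on C8 | COC(=O)[C@H]1C2(CC=CC2)[C@@H](CCOC(C)=O)[C@]3(COC4=O)C=CC(=O)[C@]4(C)[C@@H]13 | intermediate
23 | silyl enol ether: 3-(dimethylphenylsilyloxy)-2-ene from 22 | COC(=O)[C@H]1C2(CC=CC2)[C@@H](CCOC(C)=O)[C@]3(COC4=O)CC=C(O[Si](C)(C)c5ccccc5)[C@]4(C)[C@@H]13 | intermediate (not isolated)
24 | 3-ketone: 1,2-dihydro derivative of 22 | COC(=O)[C@H]1C2(CC=CC2)[C@@H](CCOC(C)=O)[C@]3(COC4=O)CCC(=O)[C@]4(C)[C@@H]13 | intermediate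
25 | 3β-alcohol: 24 with axial 3β-OH | COC(=O)[C@H]1C2(CC=CC2)[C@@H](CCOC(C)=O)[C@]3(COC4=O)CC[C@H](O)[C@]4(C)[C@@H]13 | intermediate
26 | 3-O-TBS ether of 25 | COC(=O)[C@H]1C2(CC=CC2)[C@@H](CCOC(C)=O)[C@]3(COC4=O)CC[C@H](O[Si](C)(C)C(C)(C)C)[C@]4(C)[C@@H]13 | intermediate
27 | 12-alcohol: 26 with free C12–OH and the ester epimerised to 6β | COC(=O)[C@@H]1C2(CC=CC2)[C@@H](CCO)[C@]3(COC4=O)CC[C@H](O[Si](C)(C)C(C)(C)C)[C@]4(C)[C@@H]13 | intermediate
28 | 12-tosylate of 27 | COC(=O)[C@@H]1C2(CC=CC2)[C@@H](CCOS(=O)(=O)c5ccc(C)cc5)[C@]3(COC4=O)CC[C@H](O[Si](C)(C)C(C)(C)C)[C@]4(C)[C@@H]13 | intermediate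
29 | acyloin: ring D of 28 as 2-hydroxycyclopentanone (C13/C16; positional and stereoisomers about C8) | COC(=O)[C@@H]1C2(CC(=O)C(O)C2)[C@@H](CCOS(=O)(=O)c5ccc(C)cc5)[C@]3(COC4=O)CC[C@H](O[Si](C)(C)C(C)(C)C)[C@]4(C)[C@@H]13 | intermediate
30 | enediol bis(TMS) ether: ring D as 3,4-bis(trimethylsilyloxy)cyclopent-3-ene (C13=C16, both O-silylated) | COC(=O)[C@@H]1C2(CC(O[Si](C)(C)C)=C(O[Si](C)(C)C)C2)[C@@H](CCOS(=O)(=O)c5ccc(C)cc5)[C@]3(COC4=O)CC[C@H](O[Si](C)(C)C(C)(C)C)[C@]4(C)[C@@H]13 | intermediate
31 | ammonium enolate: tetrabutylammonium enolate of the mono-TMS enediol of 30 | COC(=O)[C@@H]1C2(CC([O-])=C(O[Si](C)(C)C)C2)[C@@H](CCOS(=O)(=O)c5ccc(C)cc5)[C@]3(COC4=O)CC[C@H](O[Si](C)(C)C(C)(C)C)[C@]4(C)[C@@H]13.CCCC[N+](CCCC)(CCCC)CCCC | intermediate (not isolated)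
32 | 13-O-TMS ketone: ring C closed, 13-OTMS, 16-oxo | O=C1C[C@]23C[C@@]1(O[Si](C)(C)C)CC[C@H]2[C@]1(COC4=O)CC[C@H](O[Si](C)(C)C(C)(C)C)[C@]4(C)[C@H]1[C@@H]3C(=O)OC | intermediate (not isolated)
33 | hydroxy ketone: 13-hydroxy-16-oxo-17-nor compound with 19,20-lactone, 7-methyl ester, 3β-OTBS | O=C1C[C@]23C[C@@]1(O)CC[C@H]2[C@]1(COC4=O)CC[C@H](O[Si](C)(C)C(C)(C)C)[C@]4(C)[C@H]1[C@@H]3C(=O)OC | intermediate
34 | methylene lactone: 33 with C16=C17H2 | C=C1C[C@]23C[C@@]1(O)CC[C@H]2[C@]1(COC4=O)CC[C@H](O[Si](C)(C)C(C)(C)C)[C@]4(C)[C@H]1[C@@H]3C(=O)OC | intermediate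
35 | hydroxy dicarboxylate salt: bis(tetrabutylammonium) 7,19-dicarboxylate with free 20-OH | C=C1C[C@]23C[C@@]1(O)CC[C@H]2[C@]1(CO)CC[C@H](O[Si](C)(C)C(C)(C)C)[C@@](C)(C(=O)[O-])[C@H]1[C@@H]3C(=O)[O-].CCCC[N+](CCCC)(CCCC)CCCC.CCCC[N+](CCCC)(CCCC)CCCC | intermediate (not isolated)
36 | 3-O-TBS aldehyde diacid: 3-O-TBS ether of the target | C=C1C[C@]23C[C@@]1(O)CC[C@H]2[C@]1(C=O)CC[C@H](O[Si](C)(C)C(C)(C)C)[C@@](C)(C(=O)O)[C@H]1[C@@H]3C(=O)O | intermediate
37 | target CNP0236431.1: 3β,13-dihydroxy-20-oxo-gibberell-16-ene-7,19-dioic acid | C=C1C[C@]23C[C@@]1(O)CC[C@H]2[C@]1(C=O)CC[C@H](O)[C@@](C)(C(=O)O)[C@H]1[C@@H]3C(=O)O | target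

Total step count: 24. Longest linear sequence: 24 steps (1 to 37).

Steps most likely to fail

Step 21. Fluoride or the enolate oxygen may attack the tosylate, or proton transfer may move the enolate to C14/C15, so that ring closure occurs at oxygen or at a CH2 carbon. The fallback replaces the enolate by a radical and sets out from acyloin 29. Finkelstein exchange (NaI, acetone, 50 °C) gives the iodo acyloin F1, and TMSOTf/Et3N gives the iodo enediol bis(TMS) ether F2. Slow addition of Bu3SnH/AIBN (benzene, 80 °C) generates the C12 radical, which closes ring C by 6-exo-trig addition to the α-arm carbon of the enediol ether and is reduced to the 13,16-bis(TMS) ether F3. K2CO3/MeOH frees the 13,16-diol F4, and Parikh–Doering oxidation (SO3·pyridine, DMSO, Et3N) of its secondary C16 alcohol comes back to the route at 33.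

Step 13. The Michael equilibrium may stay on the side of the open keto ester, or the aldol condensation onto the neopentyl aldehyde may stall. The fallback closes ring A by an intramolecular Horner–Wadsworth–Emmons reaction and sets out from acetal monoacetate 16. Transesterification with ethyl 4-(diethoxyphosphoryl)-2-methyl-3-oxobutanoate (DMAP, toluene, 110 °C) gives the phosphonate tether acetal F5, and PPTS in acetone/H2O gives the phosphonate tether aldehyde F6. Cs2CO3, then K2CO3/18-crown-6 (MeCN/toluene), effects the same tethered Michael addition followed by irreversible olefination and comes back to the route at 22.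

Step 23. The hydroxy acid may relactonise before it is oxidised, or C20 may be oxidised beyond the aldehyde. The fallback protects both acids as esters before a neutral oxidation and sets out from 34. After the same Bu4NOH hydrolysis, allyl bromide (DMF, 0 °C) alkylates both carboxylates to the diallyl ester 20-alcohol F7. Dess–Martin periodinane (NaHCO3, CH2Cl2) gives the diallyl ester 20-aldehyde F8, and Pd(PPh3)4/morpholine (THF, 23 °C) removes both allyl groups and comes back to the route at 36.

Further compounds
F1 | step 21 | iodo acyloin | COC(=O)[C@@H]1C2(CC(=O)C(O)C2)[C@@H](CCI)[C@]3(COC4=O)CC[C@H](O[Si](C)(C)C(C)(C)C)[C@]4(C)[C@@H]13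
F2 | step 21 | iodo enediol bis(TMS) ether | COC(=O)[C@@H]1C2(CC(O[Si](C)(C)C)=C(O[Si](C)(C)C)C2)[C@@H](CCI)[C@]3(COC4=O)CC[C@H](O[Si](C)(C)C(C)(C)C)[C@]4(C)[C@@H]13
F3 | step 21 | 13,16-bis(TMS) ether | C[Si](C)(C)OC1C[C@]23C[C@@]1(O[Si](C)(C)C)CC[C@H]2[C@]1(COC4=O)CC[C@H](O[Si](C)(C)C(C)(C)C)[C@]4(C)[C@H]1[C@@H]3C(=O)OC
F4 | step 21 | 13,16-diol | OC1C[C@]23C[C@@]1(O)CC[C@H]2[C@]1(COC4=O)CC[C@H](O[Si](C)(C)C(C)(C)C)[C@]4(C)[C@H]1[C@@H]3C(=O)OC
F5 | step 13 | phosphonate tether acetal | COC(=O)C1=C[C@@](COC(=O)C(C)C(=O)CP(=O)(OCC)OCC)(C(OC)OC)[C@H](CCOC(C)=O)C12CC=CC2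
F6 | step 13 | phosphonate tether aldehyde | COC(=O)C1=C[C@@](COC(=O)C(C)C(=O)CP(=O)(OCC)OCC)(C=O)[C@H](CCOC(C)=O)C12CC=CC2
F7 | step 23 | diallyl ester 20-alcohol | C=C1C[C@]23C[C@@]1(O)CC[C@H]2[C@]1(CO)CC[C@H](O[Si](C)(C)C(C)(C)C)[C@@](C)(C(=O)OCC=C)[C@H]1[C@@H]3C(=O)OCC=C
F8 | step 23 | diallyl ester 20-aldehyde | C=C1C[C@]23C[C@@]1(O)CC[C@H]2[C@]1(C=O)CC[C@H](O[Si](C)(C)C(C)(C)C)[C@@](C)(C(=O)OCC=C)[C@H]1[C@@H]3C(=O)OCC=C
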